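## The problem

The target 29, (1S,3R,5S,7S,8S)-8,10-dibromo-7,11,11-trimethyl-3-(prop-1-en-2-yl)-4,6-dioxatricyclo[5.4.0.0^{1,5}]undec-9-ene, packs three rings around one carbon. Cyclohexene ring A (C1, C7–C11), an oxetane (C1, C5, O6, C7) and a tetrahydrofuran (C1, C2, C3, O4, C5) all contain the quaternary carbon C1, and the acetal carbon C5 is shared by the two oxygen rings; this numbering is used below for the corresponding atoms of every intermediate. In ring A, C1 sits between two further fully substituted carbons, C11 (CMe2) and C7 (methyl and ether oxygen), so the C1–C11 bond joins two quaternary centres and is out of reach of enolate alkylation or any other polar ring closure. Of the five stereocentres, C5 follows from C1 because the oxygen rings can only be cis-fused; the oxetane demands that C5 on C1 and O6 on C7 be cis on ring A; the C8 bromine is trans to O6; C3 is insulated by the C2 methylene and must be bought in. The oxetane acetal will not survive acid, the secondary allylic bromide ionises easily, the isopropenyl group rules out ozonolysis, dihydroxylation and strong electrophiles, and the vinyl bromide rules out lithium–halogen exchange and low-valent metals late in the route. The acetal and the C8 bromide are therefore best made last, from a carboxyl carbon at C5 and an oxygen at C8. The feature that opens the structure is the sequence C1–C11(Me2)–C10(Br)=C9 in ring A: with C5 as a carboxyl group on C1 and an oxygen on C9, this is the product pattern of a [3,3] shift of the allyl ester C5(=O)–O–C9–C10(Br)=C11Me2, and because C7 and C8 already tie C1 to C9 that ester is a δ-lactone whose rearrangement closes ring A.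

## Retrosynthesis

**C8–Br.** The bromide is cut first, back to allylic alcohol 28 with the hydroxyl cis to O6, so that an Appel substitution with inversion delivers the trans bromide. It goes last because every other operation would endanger an allylic bromide. 28 comes from its silyl ether 27 with fluoride. The forward reaction must be a clean SN2 displacement at a hindered allylic carbon.

**C5–O6 (oxetane).** Cutting the acetal bond, rather than C7–O6 (substitution at a tertiary carbon), leads to hydroxy lactol 25, and from there to spiro lactone 24 by half reduction. The forward step must activate the lactol oxygen and let the tertiary C7 oxygen close a four-membered ring. The C8 oxygen would close a five-membered ring far more easily, which is why it stays silylated until 27.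

**C5–O4 (lactone).** Lactone 24 is the cyclised form of carboxylic acid 22; cyclisation occurs once the C3 silyl ether is removed. This cut costs nothing and exposes the carboxyl group on the quaternary carbon C1.

**C1–C11 (key cut).** Acid 22 is the Ireland–Claisen product of δ-lactone 19: the silyl ketene acetal 20 forms C1–C11 while C9–O breaks. The neighbouring ring A cuts (C7–C8, C10–C11, C8–C9; see below) all leave the C1–C11 bond between quaternary carbons to be made by other means, whereas this cut makes exactly that bond. 19 has no carbocycle and no quaternary carbon. The forward reaction needs enolisation next to a β-silyloxy group without elimination, and the bromoalkenyl group at C9 trans to the C7 oxygen so that the carboxyl ends cis to it.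

**C5–O(C9) and C1–C7 (lactone assembly).** Lactone 19 is the silyl ether of hydroxy lactone 18, which is the lactonised form of aldol adduct 16. 16 is cut between C1 and C7 into ester 14 (as enolate 15) and methyl ketone 7. The ketone addition has to follow the Felkin–Anh sense set by the C8 silyloxy group. Analysis of the chelated alternatives shows that a free C9 alkoxide or a chelating ether at C8 would give the wrong C7 epimer, hence the two silyl ethers in 7.

**C8–C9 (aldol).** Ketone 7 is the bis-silyl ether of anti-diol 5, the direct aldol product of hydroxyacetone 4 and 2-bromo-3-methylbut-2-enal 3, itself made from 3-methylbut-2-enal 1. The C8/C9 relationship required by the Claisen step is anti (erythro), which is what the proline-catalysed hydroxyacetone aldol gives. D-Proline is needed for the (3R,4S) series.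

**Side chain.** Ester 14 comes from (R)-5-(prop-1-en-2-yl)dihydrofuran-2(3H)-one 11, made from the chiral-pool acid 8 through methyl ketone 10. The stereocentre of 8 becomes C3 of the target unchanged.

## Roads not taken

**Alternative 1:** Cut C7–C8. SmI2 (divalent samarium) would couple a methyl ketone carbonyl (future C7) with an aldehyde carbonyl (future C8) on a substrate that already holds the spiro lactone, giving cis-diol A1.
- Merits: the samarium-bridged diolate gives the cis-diol directly, two stereocentres are set in one mild step, and no strong base or heat is needed. In this respect it is better than the chosen plan, which needs an aldol and a Felkin-controlled addition for the same two centres.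
- Weak points: the C1–C11 bond between two quaternary carbons must already be present, so the hardest bond is left to ordinary chemistry. A1 carries a saturated C9–C10 unit with a silyloxy group, so the vinyl bromide still has to be built from a ketone flanked by CMe2 (deprotection, oxidation, regioselective conversion to the bromoalkene). The ketone is β to the lactone carbonyl, a 1,3-dicarbonyl array open to ketyl fragmentation.
- Comparison: the chosen plan makes the C1–C11 bond in its key step and delivers the vinyl bromide in place.

**Alternative 2:** Cut C10–C11. Under blue light with Ir[dF(CF3)ppy]2(dtbbpy)PF6 and Cs2CO3, an α,α-dimethyl carboxylic acid would lose CO2, and the tertiary C11 radical would add to the bromine-bearing carbon of an ynone to give β-bromoenone A2.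
- Merits: radical addition is little affected by crowding at C11, runs at room temperature, and involves no enolate next to a β-oxygen. Here it is milder than the Ireland–Claisen step.
- Weak points: again C1–C11 must pre-exist. The bromoalkynyl ketone is a fragile acceptor. The isopropenyl group is a second radical acceptor within reach of C11. A2 has a ketone at C8, so a stereoselective reduction (hydride cis to the C7 methyl) must be found on a β-bromoenone that also reacts by addition–elimination.
- Comparison: the chosen plan brings the C8 carbinol configuration in from the aldol and needs no late redox step.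

**Alternative 3:** Cut C8–C9 and the vinyl C–Br bond. TiBr4 would make a terminal alkyne attack an α-hydroxy aldehyde while bromide adds to the internal alkyne carbon, giving diol A3.
- Merits: ring A, the vinyl bromide and the C8 carbinol appear in one step, and A3 is simply the desilylated form of 24, so this road would join the chosen end game with fewer protecting-group operations. In step economy after the cyclisation it is better.
- Weak points: the quaternary pair C1–C11 (now with a propargylic CMe2) must be assembled first. A tertiary α-hydroxy aldehyde is prone to α-ketol rearrangement under a strong Lewis acid. The isopropenyl alkene is a better π-nucleophile than a terminal alkyne and is exposed to TiBr4 and adventitious HBr. The cyclisation passes through a bent endocyclic vinyl cation, and the C8 configuration depends on an uncertain chelate.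
- Comparison: the chosen plan closes ring A under basic, then neutral thermal conditions that leave the isopropenyl group alone.

Key step: step 10

Remark on the chemistry: compounds 16–19 are carried as mixtures of epimers at the carbon α to the ester carbonyl (future C1, planar in 20), and lactol 25 as a mixture of anomers; neither mixture affects the outcome.

## Route

Step 1
Reactants: 1 3-methylbut-2-enal
Product: 3 2-bromo-3-methylbut-2-enal, via dibromide 2 (not isolated)
Conditions: Br2, CH2Cl2, 0 °C; then Et3N, 0 °C → rt
Reagents that add atoms: bromine, BrBr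
Why: Bromine adds across the enal double bond and Et3N then removes the acidic α-hydrogen with loss of the tertiary β-bromide (E1cB), the standard α-bromination of enals; no stereocentre is formed.

Step 2
Reactants: 3 2-bromo-3-methylbut-2-enal; 4 hydroxyacetone (1-hydroxypropan-2-one)
Product: 5 (3R,4S)-5-bromo-3,4-dihydroxy-6-methylhept-5-en-2-one
Conditions: D-proline (30 mol %), 4 (excess), DMSO, rt
Reagents that add atoms: none
Why: Proline-catalysed direct aldol reaction of unprotected hydroxyacetone (List–Notz type): the enamine forms on the hydroxylated side and the hydrogen-bonded chair-like transition state gives anti-1,2-diols, D-proline leading to the (3R,4S) isomer; the aldehyde has no α-hydrogen and can only act as acceptor.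

Step 3
Reactants: 5 (3R,4S)-5-bromo-3,4-dihydroxy-6-methylhept-5-en-2-one
Product: 7 (3R,4S)-5-bromo-6-methyl-3-(triisopropylsilyloxy)-4-(trimethylsilyloxy)hept-5-en-2-one, via mono-silyl ether 6 (not isolated)
Conditions: iPr3SiOTf (1.05 equiv), 2,6-lutidine, CH2Cl2, −78 °C; then Me3SiOTf, −78 → 0 °C
Reagents that add atoms: triisopropylsilyl trifluoromethanesulfonate, CC(C)[Si](OS(=O)(=O)C(F)(F)F)(C(C)C)C(C)C; trimethylsilyl trifluoromethanesulfonate, C[Si](C)(C)OS(=O)(=O)C(F)(F)F
Why: Kinetic silylation: the bulky silyl triflate should take the hydroxyl next to the acetyl group because the allylic one is screened by the tetrasubstituted bromoalkene (bromine on one side, a cis methyl on the other); the small trimethylsilyl triflate then caps the hindered hydroxyl so that no alkoxide is present in step 7.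

Step 4
Reactants: 8 (R)-5-oxotetrahydrofuran-2-carboxylic acid
Product: 10 (R)-5-acetyldihydrofuran-2(3H)-one, via acid chloride 9 (not isolated)
Conditions: (COCl)2, DMF (cat.), CH2Cl2, 0 °C → rt; evaporate; Me2CuLi, Et2O, −78 °C
Reagents that add atoms: lithium dimethylcuprate (Me2CuLi), [Li+].C[Cu-]C
Why: Acid chloride formation followed by acylation of a Gilman cuprate, which stops at the ketone and leaves the lactone untouched at −78 °C; the stereocentre is never exposed to base.

Step 5
Reactants: 10 (R)-5-acetyldihydrofuran-2(3H)-one
Product: 11 (R)-5-(prop-1-en-2-yl)dihydrofuran-2(3H)-one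
Conditions: Zn, CH2Br2, TiCl4, THF/CH2Cl2, 0 °C → rt
Reagents that add atoms: dibromomethane, BrCBr
Why: Takai–Lombardo methylenation: the non-basic Zn/CH2Br2/TiCl4 reagent methylenates ketones without epimerising an adjacent oxygen-bearing stereocentre and does not attack lactones.

Step 6
Reactants: 11 (R)-5-(prop-1-en-2-yl)dihydrofuran-2(3H)-one
Product: 14 methyl (4R)-5-methyl-4-(triethylsilyloxy)hex-5-enoate, via potassium carboxylate 12 (not isolated), via hydroxy ester 13 (not isolated)
Conditions: KOH (1.0 equiv), MeOH/H2O, rt; evaporate; MeI, DMF, 0 °C; then Et3SiCl, imidazole, 0 °C → rt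
Reagents that add atoms: potassium hydroxide, [K+].[OH-]; iodomethane, CI; chlorotriethylsilane, CC[Si](Cl)(CC)CC
Why: Saponification of the γ-lactone, O-alkylation of the carboxylate salt and silylation of the freed secondary alcohol before it can relactonise, the usual way to open a γ-lactone to a protected hydroxy ester; the stereocentre is not touched.

Step 7
Reactants: 14 methyl (4R)-5-methyl-4-(triethylsilyloxy)hex-5-enoate; 7 (3R,4S)-5-bromo-6-methyl-3-(triisopropylsilyloxy)-4-(trimethylsilyloxy)hept-5-en-2-one
Product: 16 methyl (3S,4R,5S)-6-bromo-3-hydroxy-3,7-dimethyl-2-[(2R)-3-methyl-2-(triethylsilyloxy)but-3-en-1-yl]-4-(triisopropylsilyloxy)-5-(trimethylsilyloxy)oct-6-enoate (both epimers at C2), via lithium ester enolate 15 (not isolated)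
Conditions: LiN(iPr)2, THF, −78 °C; then 7, −78 °C; AcOH quench at −78 °C
Reagents that add atoms: none
Why: Aldol addition of a lithium ester enolate to a methyl ketone; with both flanking oxygens silylated no chelate can form, so the enolate should add anti to the C–OSi(iPr)3 bond (Felkin–Anh polar model), setting the tertiary carbinol (future C7) with its oxygen anti to the neighbouring silyloxy group; the centre α to the ester is formed as a mixture that is erased in 20, and any adduct that has already transferred silicon and lactonised converges on 19 after steps 8 and 9.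

Step 8
Reactants: 16 methyl (3S,4R,5S)-6-bromo-3-hydroxy-3,7-dimethyl-2-[(2R)-3-methyl-2-(triethylsilyloxy)but-3-en-1-yl]-4-(triisopropylsilyloxy)-5-(trimethylsilyloxy)oct-6-enoate
Product: 18 (4S,5R,6S)-6-(1-bromo-2-methylprop-1-en-1-yl)-4-hydroxy-4-methyl-3-[(2R)-3-methyl-2-(triethylsilyloxy)but-3-en-1-yl]-5-(triisopropylsilyloxy)tetrahydro-2H-pyran-2-one (both epimers at C3), via dihydroxy ester 17 (not isolated)
Conditions: K2CO3, MeOH, 0 °C; evaporate; DBU (cat.), PhMe, rt
Reagents that add atoms: none
Why: Base-catalysed methanolysis removes only the trimethylsilyl ether (triethylsilyl and triisopropylsilyl ethers withstand K2CO3/MeOH), and the freed allylic hydroxyl lactonises onto the methyl ester once methanol is replaced by toluene; the tertiary hydroxyl could only give a four-membered ring and the neighbouring oxygen is blocked, so only the δ-lactone can form.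

Step 9
Reactants: 18 (4S,5R,6S)-6-(1-bromo-2-methylprop-1-en-1-yl)-4-hydroxy-4-methyl-3-[(2R)-3-methyl-2-(triethylsilyloxy)but-3-en-1-yl]-5-(triisopropylsilyloxy)tetrahydro-2H-pyran-2-one
Product: 19 (4S,5R,6S)-6-(1-bromo-2-methylprop-1-en-1-yl)-4-methyl-3-[(2R)-3-methyl-2-(triethylsilyloxy)but-3-en-1-yl]-5-(triisopropylsilyloxy)-4-(trimethylsilyloxy)tetrahydro-2H-pyran-2-one (both epimers at C3)
Conditions: Me3SiOTf, 2,6-lutidine, CH2Cl2, −78 → 0 °C
Reagents that add atoms: trimethylsilyl trifluoromethanesulfonate, C[Si](C)(C)OS(=O)(=O)C(F)(F)F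
Why: Silylation of a hindered tertiary alcohol with a silyl triflate and 2,6-lutidine; the small trimethylsilyl group is chosen because it must go onto a crowded oxygen and come off later under the mildest acid.

Step 10
Reactants: 19 (4S,5R,6S)-6-(1-bromo-2-methylprop-1-en-1-yl)-4-methyl-3-[(2R)-3-methyl-2-(triethylsilyloxy)but-3-en-1-yl]-5-(triisopropylsilyloxy)-4-(trimethylsilyloxy)tetrahydro-2H-pyran-2-one
Product: 22 (1S,5R,6S)-3-bromo-2,2,6-trimethyl-1-[(2R)-3-methyl-2-(triethylsilyloxy)but-3-en-1-yl]-5-(triisopropylsilyloxy)-6-(trimethylsilyloxy)cyclohex-3-ene-1-carboxylic acid, via silyl ketene acetal 20 (not isolated), via trimethylsilyl ester 21 (not isolated)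
Conditions: Me3SiCl, Et3N, THF, −78 °C; LiN(iPr)2 added, −78 °C → rt; PhMe, 100 °C; aq. NH4Cl
Reagents that add atoms: none
Why: LiN(iPr)2 removes the hydrogen α to the lactone carbonyl and the enolate is silylated on oxygen at once by the Me3SiCl already present, giving the endocyclic silyl ketene acetal 20; on heating, 20 undergoes a concerted suprafacial [3,3] shift in which the C1–C11 bond forms between the ketene acetal carbon and the CMe2 terminus while the C9–O bond breaks, and aqueous work-up hydrolyses silyl ester 21 to acid 22. The closest known reaction type is the Ireland–Claisen ring contraction of alkenyl lactone silyl ketene acetals to cycloalkene carboxylic acids. Ring A (C1, C7, C8, C9, C10, C11) closes pericyclically through a boat transition state enforced by the lactone, a bicyclo[2.2.2]octane-like array, so no polar ring closure is involved and two fully substituted carbons can be joined. The one new stereocentre, C1, is controlled by C9: the bond must form on the lactone face that carries the bromoalkenyl group, and since the C7 silyloxy group is trans to that group the carboxyl ends cis to the C7 oxygen, as the oxetane needs; C1 is planar in 20, so both epimers of 19 converge. The selectivity the step needs is O-silylation of the enolate ahead of β-elimination of the C7 silyloxy group, secured by the internal quench at −78 °C, and reaction at the correct alkene terminus, which is fixed because only the CMe2 carbon can reach C1. The alkene terminus carries two identical methyl groups, so no alkene geometry is at stake, and bromine arrives on C10 next to CMe2. The silyloxy groups at C7 and C8 lie on the face opposite the reacting alkene and do not obstruct the boat array.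

Step 11
Reactants: 22 (1S,5R,6S)-3-bromo-2,2,6-trimethyl-1-[(2R)-3-methyl-2-(triethylsilyloxy)but-3-en-1-yl]-5-(triisopropylsilyloxy)-6-(trimethylsilyloxy)cyclohex-3-ene-1-carboxylic acid
Product: 24 (3R,5S,9R,10S)-7-bromo-10-hydroxy-6,6,10-trimethyl-3-(prop-1-en-2-yl)-9-(triisopropylsilyloxy)-2-oxaspiro[4.5]dec-7-en-1-one, via dihydroxy acid 23 (not isolated)
Conditions: AcOH/THF/H2O (3:1:1), rt → 40 °C
Reagents that add atoms: none
Why: Acidic solvolysis removes the secondary triethylsilyl and tertiary trimethylsilyl ethers while the triisopropylsilyl ether is orders of magnitude slower, and the freed C3 hydroxyl lactonises spontaneously onto the carboxyl group (five-membered ring, helped by the quaternary C1); the tertiary C7 hydroxyl could only give a β-lactone and stays free.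

Step 12
Reactants: 24 (3R,5S,9R,10S)-7-bromo-10-hydroxy-6,6,10-trimethyl-3-(prop-1-en-2-yl)-9-(triisopropylsilyloxy)-2-oxaspiro[4.5]dec-7-en-1-one
Product: 25 (3R,5S,9R,10S)-7-bromo-6,6,10-trimethyl-3-(prop-1-en-2-yl)-9-(triisopropylsilyloxy)-2-oxaspiro[4.5]dec-7-ene-1,10-diol (both anomers)
Conditions: iBu2AlH (2.2 equiv), CH2Cl2, −78 °C; aq. potassium sodium tartrate
Reagents that add atoms: none
Why: Half reduction of a γ-lactone by iBu2AlH; the aluminium lactolate is stable at −78 °C and the quaternary α-carbon retards over-reduction; the new centre C5 is an anomeric mixture of no consequence.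

Step 13
Reactants: 25 (3R,5S,9R,10S)-7-bromo-6,6,10-trimethyl-3-(prop-1-en-2-yl)-9-(triisopropylsilyloxy)-2-oxaspiro[4.5]dec-7-ene-1,10-diol
Product: 27 (1S,3R,5S,7S,8R)-10-bromo-7,11,11-trimethyl-3-(prop-1-en-2-yl)-8-(triisopropylsilyloxy)-4,6-dioxatricyclo[5.4.0.0^{1,5}]undec-9-ene, via anomeric tosylate 26 (not isolated)
Conditions: KN(SiMe3)2 (2.1 equiv), THF, −78 °C; then Ts2O (1.05 equiv), −78 → 0 °C
Reagents that add atoms: none
Why: Glycosyl-sulfonate-type anomeric activation: the lactolate is sulfonylated at the less hindered anomeric oxygen and the neighbouring tertiary alkoxide displaces the sulfonate through the oxocarbenium ion pair (4-exo-tet), the way 1,3-anhydro sugars are closed from glycosyl halides bearing a free 3-hydroxyl; C5 can only form cis-fused, so its configuration follows from C1 and C7, and because C1 is quaternary no enol ether can form by elimination.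

Step 14
Reactants: 27 (1S,3R,5S,7S,8R)-10-bromo-7,11,11-trimethyl-3-(prop-1-en-2-yl)-8-(triisopropylsilyloxy)-4,6-dioxatricyclo[5.4.0.0^{1,5}]undec-9-ene
Product: 28 (1S,3R,5S,7S,8R)-10-bromo-7,11,11-trimethyl-3-(prop-1-en-2-yl)-4,6-dioxatricyclo[5.4.0.0^{1,5}]undec-9-en-8-ol
Conditions: Bu4NF, THF, 0 °C → rt
Reagents that add atoms: none
Why: Fluoride cleavage of the silyl ether under basic conditions, to which the acetal, the vinyl bromide and both alkenes are inert; no stereocentre is affected.

Step 15
Reactants: 28 (1S,3R,5S,7S,8R)-10-bromo-7,11,11-trimethyl-3-(prop-1-en-2-yl)-4,6-dioxatricyclo[5.4.0.0^{1,5}]undec-9-en-8-ol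
Product: 29 (1S,3R,5S,7S,8S)-8,10-dibromo-7,11,11-trimethyl-3-(prop-1-en-2-yl)-4,6-dioxatricyclo[5.4.0.0^{1,5}]undec-9-ene
Conditions: CBr4, PPh3, 2,6-lutidine, CH2Cl2, 0 °C → rt
Reagents that add atoms: carbon tetrabromide, BrC(Br)(Br)Br
Why: Appel reaction: bromide displaces the alkoxyphosphonium ion of the allylic alcohol with inversion (SN2), turning the C8 oxygen cis to O6 into bromine trans to O6; C7 and C11 are quaternary, so elimination cannot compete, and 2,6-lutidine keeps the acetal free of acid.

## Compound list

1 | 3-methylbut-2-enal | CC(C)=CC=O | starting material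
2 | 2,3-dibromo-3-methylbutanal (racemic) | CC(C)(Br)C(Br)C=O | intermediate
3 | 2-bromo-3-methylbut-2-enal | CC(C)=C(Br)C=O | intermediate
4 | hydroxyacetone (1-hydroxypropan-2-one) | CC(=O)CO | starting material
5 | (3R,4S)-5-bromo-3,4-dihydroxy-6-methylhept-5-en-2-one | CC(=O)[C@H](O)[C@H](O)C(Br)=C(C)C | intermediate
6 | (3R,4S)-5-bromo-4-hydroxy-6-methyl-3-(triisopropylsilyloxy)hept-5-en-2-one | CC(=O)[C@H](O[Si](C(C)C)(C(C)C)C(C)C)[C@H](O)C(Br)=C(C)C | intermediate
7 | (3R,4S)-5-bromo-6-methyl-3-(triisopropylsilyloxy)-4-(trimethylsilyloxy)hept-5-en-2-one | CC(=O)[C@H](O[Si](C(C)C)(C(C)C)C(C)C)[C@H](O[Si](C)(C)C)C(Br)=C(C)C | intermediate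
8 | (R)-5-oxotetrahydrofuran-2-carboxylic acid | OC(=O)[C@H]1CCC(=O)O1 | starting material
9 | (R)-5-oxotetrahydrofuran-2-carbonyl chloride | ClC(=O)[C@H]1CCC(=O)O1 | intermediate
10 | (R)-5-acetyldihydrofuran-2(3H)-one | CC(=O)[C@H]1CCC(=O)O1 | intermediate
11 | (R)-5-(prop-1-en-2-yl)dihydrofuran-2(3H)-one | C=C(C)[C@H]1CCC(=O)O1 | intermediate
12 | potassium (4R)-4-hydroxy-5-methylhex-5-enoate | C=C(C)[C@H](O)CCC(=O)[O-].[K+] | intermediate
13 | methyl (4R)-4-hydroxy-5-methylhex-5-enoate | C=C(C)[C@H](O)CCC(=O)OC | intermediate
14 | methyl (4R)-5-methyl-4-(triethylsilyloxy)hex-5-enoate | C=C(C)[C@H](O[Si](CC)(CC)CC)CCC(=O)OC | intermediate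
15 | lithium enolate of 14 | C=C(C)[C@H](O[Si](CC)(CC)CC)CC=C([O-])OC.[Li+] | intermediate
16 | methyl (3S,4R,5S)-6-bromo-3-hydroxy-3,7-dimethyl-2-[(2R)-3-methyl-2-(triethylsilyloxy)but-3-en-1-yl]-4-(triisopropylsilyloxy)-5-(trimethylsilyloxy)oct-6-enoate (C2 epimers) | C=C(C)[C@H](O[Si](CC)(CC)CC)CC(C(=O)OC)[C@](C)(O)[C@H](O[Si](C(C)C)(C(C)C)C(C)C)[C@H](O[Si](C)(C)C)C(Br)=C(C)C | intermediate
17 | methyl (3S,4R,5S)-6-bromo-3,5-dihydroxy-3,7-dimethyl-2-[(2R)-3-methyl-2-(triethylsilyloxy)but-3-en-1-yl]-4-(triisopropylsilyloxy)oct-6-enoate (C2 epimers) | C=C(C)[C@H](O[Si](CC)(CC)CC)CC(C(=O)OC)[C@](C)(O)[C@H](O[Si](C(C)C)(C(C)C)C(C)C)[C@H](O)C(Br)=C(C)C | intermediate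
18 | (4S,5R,6S)-6-(1-bromo-2-methylprop-1-en-1-yl)-4-hydroxy-4-methyl-3-[(2R)-3-methyl-2-(triethylsilyloxy)but-3-en-1-yl]-5-(triisopropylsilyloxy)tetrahydro-2H-pyran-2-one (C3 epimers) | C=C(C)[C@H](O[Si](CC)(CC)CC)CC1C(=O)O[C@H](C(Br)=C(C)C)[C@@H](O[Si](C(C)C)(C(C)C)C(C)C)[C@@]1(C)O | intermediate
19 | (4S,5R,6S)-6-(1-bromo-2-methylprop-1-en-1-yl)-4-methyl-3-[(2R)-3-methyl-2-(triethylsilyloxy)but-3-en-1-yl]-5-(triisopropylsilyloxy)-4-(trimethylsilyloxy)tetrahydro-2H-pyran-2-one (C3 epimers) | C=C(C)[C@H](O[Si](CC)(CC)CC)CC1C(=O)O[C@H](C(Br)=C(C)C)[C@@H](O[Si](C(C)C)(C(C)C)C(C)C)[C@@]1(C)O[Si](C)(C)C | intermediate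
20 | (2S,3R,4S)-2-(1-bromo-2-methylprop-1-en-1-yl)-4-methyl-5-[(2R)-3-methyl-2-(triethylsilyloxy)but-3-en-1-yl]-3-(triisopropylsilyloxy)-4,6-bis(trimethylsilyloxy)-3,4-dihydro-2H-pyran | C=C(C)[C@H](O[Si](CC)(CC)CC)CC1=C(O[Si](C)(C)C)O[C@H](C(Br)=C(C)C)[C@@H](O[Si](C(C)C)(C(C)C)C(C)C)[C@@]1(C)O[Si](C)(C)C | intermediate
21 | trimethylsilyl ester of 22 | C=C(C)[C@H](O[Si](CC)(CC)CC)C[C@@]1(C(=O)O[Si](C)(C)C)[C@](C)(O[Si](C)(C)C)[C@H](O[Si](C(C)C)(C(C)C)C(C)C)C=C(Br)C1(C)C | intermediate
22 | (1S,5R,6S)-3-bromo-2,2,6-trimethyl-1-[(2R)-3-methyl-2-(triethylsilyloxy)but-3-en-1-yl]-5-(triisopropylsilyloxy)-6-(trimethylsilyloxy)cyclohex-3-ene-1-carboxylic acid | C=C(C)[C@H](O[Si](CC)(CC)CC)C[C@@]1(C(O)=O)[C@](C)(O[Si](C)(C)C)[C@H](O[Si](C(C)C)(C(C)C)C(C)C)C=C(Br)C1(C)C | intermediate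
23 | (1S,5R,6S)-3-bromo-6-hydroxy-1-[(2R)-2-hydroxy-3-methylbut-3-en-1-yl]-2,2,6-trimethyl-5-(triisopropylsilyloxy)cyclohex-3-ene-1-carboxylic acid | C=C(C)[C@H](O)C[C@@]1(C(O)=O)[C@](C)(O)[C@H](O[Si](C(C)C)(C(C)C)C(C)C)C=C(Br)C1(C)C | intermediate
24 | (3R,5S,9R,10S)-7-bromo-10-hydroxy-6,6,10-trimethyl-3-(prop-1-en-2-yl)-9-(triisopropylsilyloxy)-2-oxaspiro[4.5]dec-7-en-1-one | C=C(C)[C@H]1C[C@@]2(C(=O)O1)[C@](C)(O)[C@H](O[Si](C(C)C)(C(C)C)C(C)C)C=C(Br)C2(C)C | intermediate
25 | (3R,5S,9R,10S)-7-bromo-6,6,10-trimethyl-3-(prop-1-en-2-yl)-9-(triisopropylsilyloxy)-2-oxaspiro[4.5]dec-7-ene-1,10-diol (anomers) | C=C(C)[C@H]1C[C@@]2(C(O)O1)[C@](C)(O)[C@H](O[Si](C(C)C)(C(C)C)C(C)C)C=C(Br)C2(C)C | intermediate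
26 | potassium 10-alkoxide of the 1-O-(p-toluenesulfonyl) derivative of 25 | C=C(C)[C@H]1C[C@@]2(C(OS(=O)(=O)c3ccc(C)cc3)O1)[C@](C)([O-])[C@H](O[Si](C(C)C)(C(C)C)C(C)C)C=C(Br)C2(C)C.[K+] | intermediate
27 | (1S,3R,5S,7S,8R)-10-bromo-7,11,11-trimethyl-3-(prop-1-en-2-yl)-8-(triisopropylsilyloxy)-4,6-dioxatricyclo[5.4.0.0^{1,5}]undec-9-ene | C=C(C)[C@H]1C[C@@]23[C@@H](O1)O[C@]2(C)[C@H](O[Si](C(C)C)(C(C)C)C(C)C)C=C(Br)C3(C)C | intermediate
28 | (1S,3R,5S,7S,8R)-10-bromo-7,11,11-trimethyl-3-(prop-1-en-2-yl)-4,6-dioxatricyclo[5.4.0.0^{1,5}]undec-9-en-8-ol | C=C(C)[C@H]1C[C@@]23[C@@H](O1)O[C@]2(C)[C@H](O)C=C(Br)C3(C)C | intermediate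
29 | (1S,3R,5S,7S,8S)-8,10-dibromo-7,11,11-trimethyl-3-(prop-1-en-2-yl)-4,6-dioxatricyclo[5.4.0.0^{1,5}]undec-9-ene | C=C(C)[C@H]1C[C@@]23[C@@H](O1)O[C@]2(C)[C@@H](Br)C=C(Br)C3(C)C | target

## Step count and least certain steps

Total: 15 steps. Longest linear sequence: 12 steps (steps 1–3 and 7–15 from 1; the branch from 8 through steps 4–6 and 7–15 is equally long).

**Step 10 (key step).** The likeliest failure is loss of the C7 silyloxy group by β-elimination from the lactone enolate before it is silylated, made worse by slow removal of the hindered α-hydrogen. A sluggish shift through the crowded boat array, with decay of the ketene acetal at 100 °C, is the second concern. The fallback changes how the β-oxygen is carried and sets out from 18. With 2.2 equivalents of LiN(iPr)2 the tertiary hydroxyl is deprotonated first, so the enolate carries a β-oxide that cannot leave (the known Ireland–Claisen rearrangement of β-hydroxy ester dianions). Me3SiCl then silylates both oxygens, and heating with mildly acidic work-up should give the hydroxy acid F1, which the conditions of step 11 convert into 24.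

**Step 15.** The displacement at C8 is next to a quaternary carbon. Ionisation may take over from direct substitution, with loss of stereochemical integrity, a methyl shift from C7, or opening of the acid-labile acetal by phosphonium species. The fallback exchanges oxygen for bromine before the acetal exists and sets out from 24. Bu4NF should give the diol lactone F2 (the compound labelled A3 above). CBr4/PPh3 should brominate only its secondary allylic hydroxyl with inversion, giving the bromo lactone F3; the cis tertiary hydroxyl cannot form an epoxide. iBu2AlH at −78 °C gives the bromo lactol F4. The oxetane is then closed under neutral Mitsunobu conditions (PPh3, diisopropyl azodicarboxylate), chosen because an alkoxide would displace the now trans bromide. The fallback returns to the route at 29.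

**Step 13.** Before the four-membered ring closes, the tertiary potassium alkoxide may take over the silyl group from the neighbouring C8 oxygen, or the lactolate may open to its hydroxy aldehyde tautomer. Either process puts the sulfonate on the wrong oxygen or leads to the five-membered acetal through the C8 oxygen. The fallback replaces the sulfonate/alkoxide pair by a redox condensation without base, from 25 to 27: PPh3 and diisopropyl azodicarboxylate activate the more acidic, less hindered lactol hydroxyl as an oxyphosphonium ion, and the tertiary hydroxyl closes the ring without ever being an alkoxide. No new compound is involved.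

**Step 7.** Facial selectivity may be poor if a lithium chelate competes with the Felkin–Anh pathway. The basic ester enolate may also enolise the methyl ketone instead of adding, and the adduct may revert on warming. The fallback is a Mukaiyama aldol addition and sets out from 14. LiN(iPr)2 and Me3SiCl give the silyl ketene acetal F5, which is added to 7 with BF3·OEt2 in CH2Cl2 at −78 °C. The monodentate Lewis acid cannot chelate and the nucleophile is not basic. The fallback returns at 16.

**Step 2.** The hindered, conjugated acceptor is outside the usual range of the proline-catalysed hydroxyacetone aldol. Low diastereo- or enantioselectivity, or diversion of the catalyst as an iminium ion of the enal, is possible. The fallback leaves enamine catalysis and sets out from 3. A Wittig reaction with 1-(triphenylphosphoranylidene)propan-2-one gives the (E)-dienone F6. Catalytic asymmetric nucleophilic epoxidation of the enone double bond follows (La(OiPr)3, BINOL of the sense that gives the 2R,3R oxirane, Ph3As=O, tBuOOH); the tetrasubstituted bromoalkene is not attacked. This should give the trans-epoxy ketone F7. Acid-catalysed hydrolysis (HClO4 cat., THF/H2O) opens it at the allylic carbon with inversion and returns to the route at 5.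

**Step 3.** Site selectivity between the two secondary hydroxyls may be incomplete. The fallback protects both and then deprotects selectively, setting out from 5. Me3SiCl/imidazole gives the bis(trimethylsilyl) ether F8. Brief K2CO3/MeOH at −20 °C should cleave the less hindered, more electrophilic silyl ether next to the ketone, giving the mono-silyl ether F9. iPr3SiOTf/2,6-lutidine then returns to the route at 7.

Further compounds

F1 | step 10 | (1S,5R,6S)-3-bromo-6-hydroxy-2,2,6-trimethyl-1-[(2R)-3-methyl-2-(triethylsilyloxy)but-3-en-1-yl]-5-(triisopropylsilyloxy)cyclohex-3-ene-1-carboxylic acid | C=C(C)[C@H](O[Si](CC)(CC)CC)C[C@@]1(C(O)=O)[C@](C)(O)[C@H](O[Si](C(C)C)(C(C)C)C(C)C)C=C(Br)C1(C)C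
F2 | step 15 | (3R,5S,9R,10S)-7-bromo-9,10-dihydroxy-6,6,10-trimethyl-3-(prop-1-en-2-yl)-2-oxaspiro[4.5]dec-7-en-1-one | C=C(C)[C@H]1C[C@@]2(C(=O)O1)[C@](C)(O)[C@H](O)C=C(Br)C2(C)C
F3 | step 15 | (3R,5S,9S,10S)-7,9-dibromo-10-hydroxy-6,6,10-trimethyl-3-(prop-1-en-2-yl)-2-oxaspiro[4.5]dec-7-en-1-one | C=C(C)[C@H]1C[C@@]2(C(=O)O1)[C@](C)(O)[C@@H](Br)C=C(Br)C2(C)C
F4 | step 15 | (3R,5S,9S,10S)-7,9-dibromo-6,6,10-trimethyl-3-(prop-1-en-2-yl)-2-oxaspiro[4.5]dec-7-ene-1,10-diol (anomers) | C=C(C)[C@H]1C[C@@]2(C(O)O1)[C@](C)(O)[C@@H](Br)C=C(Br)C2(C)C
F0 | step 13 | none | none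
F5 | step 7 | methyl trimethylsilyl ketene acetal of 14 (E/Z mixture) | C=C(C)[C@H](O[Si](CC)(CC)CC)CC=C(OC)O[Si](C)(C)C
F6 | step 2 | (3E)-5-bromo-6-methylhepta-3,5-dien-2-one | CC(=O)/C=C/C(Br)=C(C)C
F7 | step 2 | 1-[(2R,3R)-3-(1-bromo-2-methylprop-1-en-1-yl)oxiran-2-yl]ethan-1-one | CC(=O)[C@@H]1O[C@H]1C(Br)=C(C)C
F8 | step 3 | (3R,4S)-5-bromo-6-methyl-3,4-bis(trimethylsilyloxy)hept-5-en-2-one | CC(=O)[C@H](O[Si](C)(C)C)[C@H](O[Si](C)(C)C)C(Br)=C(C)C
F9 | step 3 | (3R,4S)-5-bromo-3-hydroxy-6-methyl-4-(trimethylsilyloxy)hept-5-en-2-one | CC(=O)[C@H](O)[C@H](O[Si](C)(C)C)C(Br)=C(C)C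
A1 | alternative 1 | 7-(tert-butyldimethylsilyloxy)-9,10-dihydroxy-6,6,10-trimethyl-3-(prop-1-en-2-yl)-2-oxaspiro[4.5]decan-1-one (cis-9,10-diol) | C=C(C)[C@H]1C[C@@]2(C(=O)O1)[C@](C)(O)[C@H](O)C[C@@H](O[Si](C)(C)C(C)(C)C)C2(C)C
A2 | alternative 2 | 7-bromo-6,6,10-trimethyl-3-(prop-1-en-2-yl)-10-(triethylsilyloxy)-2-oxaspiro[4.5]dec-7-ene-1,9-dione | C=C(C)[C@H]1C[C@@]2(C(=O)O1)[C@](C)(O[Si](CC)(CC)CC)C(=O)C=C(Br)C2(C)C
A3 | alternative 3 | (3R,5S,9R,10S)-7-bromo-9,10-dihydroxy-6,6,10-trimethyl-3-(prop-1-en-2-yl)-2-oxaspiro[4.5]dec-7-en-1-one | C=C(C)[C@H]1C[C@@]2(C(=O)O1)[C@](C)(O)[C@H](O)C=C(Br)C2(C)C
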